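The plant chemist and the lab head disagree about one flask: the north-east recipe, left standing to the asked time.

| flask | solid substrate | gas phase | protic impurity | free catalyst | remark | time |
|---|---|---|---|---|---|---|
| north-east | 0.061 M | 13 mM (held) | 0.0122 M | 3 mM | the very flask that is asked about, followed so far |  |
| south | 0.061 M | 13 mM (held) | 0.024 M | 3 mM | run made earlier |  |
| flask | 0.061 M | 13 mM (held) | 0.0122 M | 3.0 mM |  | 10 d |

- north-east (time / d: product / %, solid substrate / %): 0.625: 17.9, 28.8; 1.25: 33.8, 4.0; 1.67: 37.4, 0; 2.50: 41.7, 0.6; 3.00: 41.7, 0; 4.00: 42.1, 0.5
- south (time / d: product / %, solid substrate / %): 0.625: 16.8, 23.7; 0.833: 23.7, 9.0; 1.25: 28.1, 0.1; 2.08: 34.2, 1.0; 3.00: 38.2, 0; 5.00: 36.9, 0.6; 8.00: 38.4, 0.2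

(each reading ± 1 percentage point)

- amount of product at 10 d, in percent of the solid substrate charged
- concentration of dissolved gas in solution at 10 d, in percent of saturation

- solid, in amounts per volume of the solution: solid substrate
- at the start none of the gas phase is in solution
- at the start none of the solid substrate is in solution

The plant chemist counts per catalyst. She takes the last north-east product, 42.1% at 4.00 d, multiplies by c(solid substrate) 0.061 M, divides by c(free catalyst) 3 mM, and gets 8.56. This is the turnover number N, the moles of product per mole of free catalyst charged by the time product stops rising. With the gas, the solid substrate and the impurity held at their charges, her rule is that yield equals N times c(free catalyst) over c(solid substrate).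

The lab head counts per impurity. In his view each mole of protic impurity costs one mole of substrate, the catalyst merely works slowly, and the missing charge waits unseen in solution. So the north-east recipe should creep on to 80.0%.

She answers in powers of ten. From north-east to south the logarithm of the impurity rises by 0.294, and his view asks the logarithm of the plateau to fall by 0.120, but the last readings of the two runs show a fall of 0.0400, which is smaller. He objects that the north-east readings end at 4.00 d, well short of 10 d. She points to south, which reads 38.2% at 3.00 d and 38.4% at 8.00 d, a difference within the scatter of 1 percentage point.

The forecast takes her side, with 42% of product and 99% of saturation: “The plateau looks like a true stop”.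

The simulation gives 42.9% of product and 100% of saturation; that product is 8.72 turnovers in this flask against the 8.56 read from north-east.

    gas phase ⇌ dissolved gas, rate k1*(csat - [dissolved gas]) (kL = 4.40 h⁻¹)
    starting material + dissolved gas + free catalyst → free catalyst + product (k = 1900 L² mol⁻² h⁻¹)
    dissolved gas + free catalyst → spent catalyst (k = 4.40 L mol⁻¹ h⁻¹)
    starting material + protic impurity → quenched substrate (k = 4.10 L mol⁻¹ h⁻¹)
    solid substrate ⇌ starting material, rate k5*(cs5 - [starting material]) while solid is left; crystals form when [starting material] > cs5 (solubility = 32.0 mM, k = 0.190 h⁻¹)

Product in this flask stops short of the charge mainly because dissolved gas converts free catalyst into spent catalyst, >99.9% of the catalyst charge at 10 d. The same flask without that step reaches 81.2%, close to the lab head's 80.0%, so in that run the forecast's number would miss and his count would come near.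

The neighbour charged with 7.5 × 10⁻⁴ M of free catalyst, all else as in the recipe, has a logarithm of the catalyst charge lower by 0.602, so N promises 10.5% of product. That neighbour gives 12.0% of product at 10 d.

The runs are simulated for an exercise; the scatter is artificial.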